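**Plan**
- Retrosynthesis: cut the two phenol O–Me bonds and the enedione C=C (ring-closing metathesis), then the aryl–CH bridgehead bond (ketone arylation, deoxygenation), then the two cyclohexene ring bonds that flank the prenyl-bearing quaternary carbon and the ring CH2.
- Enabling feature: in the cyclohexene ring of the benzobicyclo[3.2.1]octene, the bridgehead CH between the prenylated quaternary carbon and the ring CH2 can be carried as a ketone. The ring is then a 1,5-diketone retron: the aryl-bearing quaternary carbon is a Michael site and the methyl-bearing alkene carbon an aldol site. The phenol oxygen ortho to the aryl–C bond ties donor and acceptor together as an aryl β-keto ester.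
- Forward order: aryl glyoxylate → aryl β-keto ester → enone; the key step closes the lactone ring and the cyclohexenone; then lactone opening, alkene shift, benzo bridge (indane ring), deoxygenation, enedione ring by metathesis, hydroquinone by oxidative demethylation and reduction.
- Stereochemistry: both quaternary centres come from the catalyst-controlled, tether-directed Michael step (cis-fused); the bridgehead CH follows from the bridge.

Key step: step 6

Remark: the squaramide pseudo-enantiomer that gives the configuration drawn for 13 and 14 has to be chosen by trial of both; compounds 1, 2, 6, 7, 11 and 23 are taken as commercial.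

**Route**

Step 1
Reactants: 1 2-bromo-1,4-dimethoxybenzene; 2 dimethyl oxalate
Product: 4 methyl 2-(2-bromo-3,6-dimethoxyphenyl)-2-oxoacetate, via aryllithium 3 (not isolated)
Conditions: LiN(i-Pr)2, THF, −78 °C; then 2 (excess), −78 °C
Reagents that add atoms: none
Why: Directed ortho-lithiation at the position flanked by Br and OMe, followed by acylation with the diester, should give the aryl α-keto ester.

Step 2
Reactants: 4 methyl 2-(2-bromo-3,6-dimethoxyphenyl)-2-oxoacetate
Product: 5 methyl 2-(2-bromo-6-hydroxy-3-methoxyphenyl)-2-oxoacetate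
Conditions: BCl3, CH2Cl2, −78 → 0 °C
Reagents that add atoms: none
Why: Chelation of boron between the aryl ketone and the ortho methoxy group should direct selective cleavage of that ether only.

Step 3
Reactants: 6 tert-butyl acetoacetate; 7 prenyl bromide
Product: 8 tert-butyl 2-acetyl-5-methylhex-4-enoate (racemic)
Conditions: K2CO3, acetone, 56 °C
Reagents that add atoms: none
Why: C-alkylation of the β-keto ester enolate with the primary allylic bromide (SN2) should install the prenyl group.

Step 4
Reactants: 5 methyl 2-(2-bromo-6-hydroxy-3-methoxyphenyl)-2-oxoacetate; 8 tert-butyl 2-acetyl-5-methylhex-4-enoate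
Product: 10 3-bromo-4-methoxy-2-(2-methoxy-2-oxoacetyl)phenyl 2-acetyl-5-methylhex-4-enoate, via acylketene 9 (not isolated)
Conditions: PhMe, 110 °C (t-BuOH distilled off)
Reagents that add atoms: none
Why: Thermal loss of tert-butanol from the tert-butyl β-keto ester should give the α-oxoketene, which the phenol traps (transacetoacetylation).

Step 5
Reactants: 10 3-bromo-4-methoxy-2-(2-methoxy-2-oxoacetyl)phenyl 2-acetyl-5-methylhex-4-enoate; 11 1-(triphenylphosphoranylidene)propan-2-one
Product: 12 methyl 2-[2-(2-acetyl-5-methylhex-4-enoyloxy)-6-bromo-5-methoxyphenyl]-4-oxopent-2-enoate (E/Z mixture)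
Conditions: PhMe, 80 °C
Reagents that add atoms: none
Why: Wittig olefination with the stabilised ylide should occur only at the activated α-keto ester carbonyl.

Step 6
Reactants: 12 methyl 2-[2-(2-acetyl-5-methylhex-4-enoyloxy)-6-bromo-5-methoxyphenyl]-4-oxopent-2-enoate
Product: 14 methyl 1-bromo-2-methoxy-9-methyl-6a-(3-methylbut-2-enyl)-6,7-dioxo-6a,7-dihydro-6H-benzo[c]chromene-10a(10H)-carboxylate (cis-fused; 6a-prenyl cis to 10a-CO2Me), via Michael adduct 13 (not isolated)
Conditions: quinidine- or quinine-derived squaramide (10 mol %, pseudo-enantiomer chosen to give 13 as drawn), PhMe, 0 °C; then p-TsOH·H2O (20 mol %), 60 °C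
Reagents that add atoms: none
Why: The squaramide deprotonates the β-keto ester and holds the enone by hydrogen bonding, so the tertiary carbanion adds in a 6-exo-trig Michael reaction to the aryl-bearing carbon (β to the ketone), closing the dihydrocoumarin ring and joining the two future quaternary carbons; p-TsOH then enolises the acetyl group, which attacks the methyl ketone in a 6-(enolexo)-exo-trig aldol reaction and dehydrates to the cyclohexenone, forming the second bond. The closest known reaction type is the organocatalytic Robinson annulation (Michael addition then aldol condensation) of α-substituted β-keto esters with enones, here made intramolecular through the aryl ester. Both new stereocentres arise in the Michael step: the absolute configuration comes from the chiral catalyst, and the relative configuration (acetyl cis to the 2-oxopropyl chain) from the requirement that only this adduct closes the cis-fused ring while the other can revert by retro-Michael reaction. The step needs 6-exo attack at the hindered aryl-bearing carbon over 7-endo attack at the CH carbon, which ring size and activation by the ketone should secure; it also needs aldol attack of the acetyl methyl on the unhindered methyl ketone over the reverse mode, which the neopentyl position of the acetyl carbonyl should secure. The acidic second stage avoids Claisen-type acyl transfer to the aryl ester.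

Step 7
Reactants: 14 methyl 1-bromo-2-methoxy-9-methyl-6a-(3-methylbut-2-enyl)-6,7-dioxo-6a,7-dihydro-6H-benzo[c]chromene-10a(10H)-carboxylate
Product: 16 dimethyl 2-(2-bromo-3,6-dimethoxyphenyl)-4-methyl-1-(3-methylbut-2-enyl)-6-oxocyclohex-4-ene-1,2-dicarboxylate (1-CO2Me cis to the aryl group), via phenol 15 (not isolated)
Conditions: K2CO3, MeOH, 0 °C; then MeI, DMF, 23 °C
Reagents that add atoms: methanol, CO; iodomethane, CI
Why: Transesterification of the aryl lactone followed by Williamson O-methylation of the phenoxide should free the aryl group to rotate, so that its other ortho carbon can later reach the ring ketone.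

Step 8
Reactants: 16 dimethyl 2-(2-bromo-3,6-dimethoxyphenyl)-4-methyl-1-(3-methylbut-2-enyl)-6-oxocyclohex-4-ene-1,2-dicarboxylate
Product: 18 dimethyl 2-(2-bromo-3,6-dimethoxyphenyl)-4-methyl-1-(3-methylbut-2-enyl)-6-oxocyclohex-3-ene-1,2-dicarboxylate, via potassium dienolate 17 (not isolated)
Conditions: KOt-Bu, THF, −20 °C; then AcOH, −78 °C
Reagents that add atoms: none
Why: γ-Deprotonation to the thermodynamic endocyclic dienolate and kinetic α-protonation should move the alkene out of conjugation (deconjugation as known for isophorone-type enones).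

Step 9
Reactants: 18 dimethyl 2-(2-bromo-3,6-dimethoxyphenyl)-4-methyl-1-(3-methylbut-2-enyl)-6-oxocyclohex-3-ene-1,2-dicarboxylate
Product: 19 dimethyl 9-hydroxy-1,4-dimethoxy-7-methyl-10-(3-methylbut-2-enyl)-8,9-dihydro-5H-5,9-methanobenzo[7]annulene-5,10-dicarboxylate (10-CO2Me syn to the benzo ring, prenyl syn to the alkene bridge)
Conditions: NiBr2(bipy) (10 mol %), Mn powder, DMF, 50 °C
Reagents that add atoms: none
Why: Nickel-catalysed reductive intramolecular addition of the aryl bromide to the ketone (Barbier/Nozaki–Hiyama type) should close the five-membered ring under neutral conditions that leave the β,γ-alkene in place; the carbinol carbon is a bridgehead, so its configuration is fixed by the bridge.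

Step 10
Reactants: 19 dimethyl 9-hydroxy-1,4-dimethoxy-7-methyl-10-(3-methylbut-2-enyl)-8,9-dihydro-5H-5,9-methanobenzo[7]annulene-5,10-dicarboxylate
Product: 20 the 9-O-(methoxyoxalyl) ester of 19
Conditions: ClC(=O)CO2Me, DMAP (cat.), Et3N, CH2Cl2, 0 °C
Reagents that add atoms: methyl chlorooxoacetate, COC(=O)C(Cl)=O
Why: Acylation of the tertiary bridgehead alcohol should give the oxalate needed for radical deoxygenation, without the strong base that could trigger a retro-aldol cleavage.

Step 11
Reactants: 20 the 9-O-(methoxyoxalyl) ester of 19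
Product: 21 dimethyl 1,4-dimethoxy-7-methyl-10-(3-methylbut-2-enyl)-8,9-dihydro-5H-5,9-methanobenzo[7]annulene-5,10-dicarboxylate
Conditions: Bu3SnH, AIBN (cat.), PhMe, 110 °C
Reagents that add atoms: none
Why: Barton-type radical deoxygenation of the tertiary oxalate should give a bridgehead radical that takes hydrogen at the only accessible site, so the CH configuration follows from the ring system.

Step 12
Reactants: 21 dimethyl 1,4-dimethoxy-7-methyl-10-(3-methylbut-2-enyl)-8,9-dihydro-5H-5,9-methanobenzo[7]annulene-5,10-dicarboxylate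
Product: 22 1,4-dimethoxy-7-methyl-10-(3-methylbut-2-enyl)-8,9-dihydro-5H-5,9-methanobenzo[7]annulene-5,10-dicarbaldehyde
Conditions: i-Bu2AlH, CH2Cl2, −78 °C
Reagents that add atoms: none
Why: Both esters sit on quaternary carbons, so their aluminium hemiacetals should survive at low temperature and give the dialdehyde on work-up.

Step 13
Reactants: 22 1,4-dimethoxy-7-methyl-10-(3-methylbut-2-enyl)-8,9-dihydro-5H-5,9-methanobenzo[7]annulene-5,10-dicarbaldehyde; 23 vinylmagnesium bromide (one equivalent is consumed per aldehyde; the second equivalent is entered under the reagents that add atoms)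
Product: 24 the 5,10-bis(1-hydroxyprop-2-enyl) compound (mixture of carbinol epimers)
Conditions: 23 (3 equiv), THF, −78 → 23 °C; then aq. NH4Cl
Reagents that add atoms: vinylmagnesium bromide (second equivalent), C=C[Mg]Br
Why: Two successive Grignard 1,2-additions, one equivalent of 23 per aldehyde, should give the bis-allylic diol, the excess reagent and the warming driving the second addition even if the first alkoxide rests as a lactolate on the neighbouring aldehyde; the carbinol configurations do not matter because both are oxidised later.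

Step 14
Reactants: 24 the 5,10-bis(1-hydroxyprop-2-enyl) compound
Product: 25 the cyclohex-2-ene-1,4-diol annulated across the two quaternary carbons (O,O′-dimethyl ether of the target with both enedione carbonyls as CH–OH)
Conditions: second-generation Grubbs catalyst (5 mol %), CH2Cl2, 40 °C
Reagents that add atoms: none
Why: Ring-closing metathesis of the two monosubstituted alkenes should form the six-membered ring much faster than any reaction of the trisubstituted prenyl or ring alkenes.

Step 15
Reactants: 25 the cyclohex-2-ene-1,4-diol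
Product: 26 the O,O′-dimethyl ether of the target
Conditions: Dess–Martin periodinane, CH2Cl2, 23 °C
Reagents that add atoms: none
Why: Oxidation of both allylic alcohols should give the cis-enedione.

Step 16
Reactants: 26 the O,O′-dimethyl ether of the target
Product: 28 CNP0513322.1 (target), via quinone 27 (not isolated)
Conditions: (NH4)2Ce(NO3)6, MeCN–H2O, 0 °C; then Na2S2O4, H2O–EtOAc, 0 °C
Reagents that add atoms: water, O
Why: Oxidative demethylation of the 1,4-dimethoxyarene to the p-quinone and immediate dithionite reduction should give the hydroquinone without touching the prenyl group or the stereocentres.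

**Compound list**

1 | 2-bromo-1,4-dimethoxybenzene | COc1ccc(OC)c(Br)c1 | starting material
2 | dimethyl oxalate | COC(=O)C(=O)OC | starting material
3 | (2-bromo-3,6-dimethoxyphenyl)lithium | [Li]c1c(OC)ccc(OC)c1Br | intermediate
4 | methyl 2-(2-bromo-3,6-dimethoxyphenyl)-2-oxoacetate | COC(=O)C(=O)c1c(OC)ccc(OC)c1Br | intermediate
5 | methyl 2-(2-bromo-6-hydroxy-3-methoxyphenyl)-2-oxoacetate | COC(=O)C(=O)c1c(O)ccc(OC)c1Br | intermediate
6 | tert-butyl acetoacetate | CC(=O)CC(=O)OC(C)(C)C | starting material
7 | prenyl bromide (1-bromo-3-methylbut-2-ene) | CC(C)=CCBr | starting material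
8 | tert-butyl 2-acetyl-5-methylhex-4-enoate (racemic) | CC(C)=CCC(C(C)=O)C(=O)OC(C)(C)C | intermediate
9 | 2-acetyl-5-methylhexa-1,4-dien-1-one (acetyl(prenyl)ketene) | CC(C)=CCC(=C=O)C(C)=O | intermediate
10 | 3-bromo-4-methoxy-2-(2-methoxy-2-oxoacetyl)phenyl 2-acetyl-5-methylhex-4-enoate (racemic, enolisable) | CC(C)=CCC(C(C)=O)C(=O)Oc1ccc(OC)c(Br)c1C(=O)C(=O)OC | intermediate
11 | 1-(triphenylphosphoranylidene)propan-2-one | CC(=O)C=P(c1ccccc1)(c1ccccc1)c1ccccc1 | starting material
12 | methyl 2-[2-(2-acetyl-5-methylhex-4-enoyloxy)-6-bromo-5-methoxyphenyl]-4-oxopent-2-enoate (E/Z mixture) | CC(C)=CCC(C(C)=O)C(=O)Oc1ccc(OC)c(Br)c1C(=CC(C)=O)C(=O)OC | intermediate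
13 | methyl 3-acetyl-5-bromo-6-methoxy-3-(3-methylbut-2-enyl)-2-oxo-4-(2-oxopropyl)chromane-4-carboxylate (acetyl cis to 2-oxopropyl; configuration as in SMILES) | CC(C)=CC[C@@]1(C(C)=O)C(=O)Oc2ccc(OC)c(Br)c2[C@]1(C(=O)OC)CC(C)=O | intermediate
14 | methyl 1-bromo-2-methoxy-9-methyl-6a-(3-methylbut-2-enyl)-6,7-dioxo-6a,7-dihydro-6H-benzo[c]chromene-10a(10H)-carboxylate (cis-fused; configuration as in SMILES) | CC(C)=CC[C@@]12C(=O)Oc3ccc(OC)c(Br)c3[C@]1(C(=O)OC)CC(C)=CC2=O | intermediate
15 | dimethyl 2-(2-bromo-6-hydroxy-3-methoxyphenyl)-4-methyl-1-(3-methylbut-2-enyl)-6-oxocyclohex-4-ene-1,2-dicarboxylate (1-CO2Me cis to aryl) | CC(C)=CC[C@]1(C(=O)OC)C(=O)C=C(C)C[C@@]1(C(=O)OC)c1c(O)ccc(OC)c1Br | intermediate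
16 | dimethyl 2-(2-bromo-3,6-dimethoxyphenyl)-4-methyl-1-(3-methylbut-2-enyl)-6-oxocyclohex-4-ene-1,2-dicarboxylate (1-CO2Me cis to aryl) | CC(C)=CC[C@]1(C(=O)OC)C(=O)C=C(C)C[C@@]1(C(=O)OC)c1c(OC)ccc(OC)c1Br | intermediate
17 | potassium dienolate of 16 (through-conjugated, endocyclic) | CC(C)=CC[C@]1(C(=O)OC)C([O-])=CC(C)=C[C@@]1(C(=O)OC)c1c(OC)ccc(OC)c1Br.[K+] | intermediate
18 | dimethyl 2-(2-bromo-3,6-dimethoxyphenyl)-4-methyl-1-(3-methylbut-2-enyl)-6-oxocyclohex-3-ene-1,2-dicarboxylate (1-CO2Me cis to aryl) | CC(C)=CC[C@]1(C(=O)OC)C(=O)CC(C)=C[C@@]1(C(=O)OC)c1c(OC)ccc(OC)c1Br | intermediate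
19 | dimethyl 9-hydroxy-1,4-dimethoxy-7-methyl-10-(3-methylbut-2-enyl)-8,9-dihydro-5H-5,9-methanobenzo[7]annulene-5,10-dicarboxylate (10-CO2Me syn to benzo ring) | CC(C)=CC[C@@]1(C(=O)OC)[C@@]2(C(=O)OC)C=C(C)C[C@]1(O)c1c(OC)ccc(OC)c12 | intermediate
20 | 9-O-(methoxyoxalyl) ester of 19 | CC(C)=CC[C@@]1(C(=O)OC)[C@@]2(C(=O)OC)C=C(C)C[C@]1(OC(=O)C(=O)OC)c1c(OC)ccc(OC)c12 | intermediate
21 | dimethyl 1,4-dimethoxy-7-methyl-10-(3-methylbut-2-enyl)-8,9-dihydro-5H-5,9-methanobenzo[7]annulene-5,10-dicarboxylate (10-CO2Me syn to benzo ring) | CC(C)=CC[C@@]1(C(=O)OC)[C@@]2(C(=O)OC)C=C(C)C[C@@H]1c1c(OC)ccc(OC)c12 | intermediate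
22 | 1,4-dimethoxy-7-methyl-10-(3-methylbut-2-enyl)-8,9-dihydro-5H-5,9-methanobenzo[7]annulene-5,10-dicarbaldehyde | CC(C)=CC[C@@]1(C=O)[C@@]2(C=O)C=C(C)C[C@@H]1c1c(OC)ccc(OC)c12 | intermediate
23 | vinylmagnesium bromide | C=C[Mg]Br | starting material
24 | 5,10-bis(1-hydroxyprop-2-enyl)-1,4-dimethoxy-7-methyl-10-(3-methylbut-2-enyl)-8,9-dihydro-5H-5,9-methanobenzo[7]annulene (carbinol epimers) | CC(C)=CC[C@@]1(C(O)C=C)[C@@]2(C(O)C=C)C=C(C)C[C@@H]1c1c(OC)ccc(OC)c12 | intermediate
25 | O,O′-dimethyl ether of the target with both enedione carbonyls reduced to CH–OH (carbinol epimers) | CC(C)=CC[C@@]12C(O)C=CC(O)[C@@]13C=C(C)C[C@@H]2c1c(OC)ccc(OC)c13 | intermediate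
26 | O,O′-dimethyl ether of the target | CC(C)=CC[C@@]12C(=O)C=CC(=O)[C@@]13C=C(C)C[C@@H]2c1c(OC)ccc(OC)c13 | intermediate
27 | p-quinone corresponding to the target | CC(C)=CC[C@@]12C(=O)C=CC(=O)[C@@]13C=C(C)C[C@@H]2C1=C3C(=O)C=CC1=O | intermediate
28 | CNP0513322.1 | CC(C)=CC[C@@]12C(=O)C=CC(=O)[C@@]13C=C(C)C[C@@H]2c1c(O)ccc(O)c13 | target

**Step count and risks**

Total steps: 16. Longest linear sequence: 15 (steps 1, 2, 4–16; step 3 is a side branch).

Steps most likely to fail:

1. Step 6. The Michael addition may stall at the congested aryl-bearing carbon, take the 7-endo course or give the trans adduct, and the acid stage may cyclise the prenyl group onto a carbonyl oxygen. Fallback, setting out from 5: heating 5 with 2,2,6-trimethyl-4H-1,3-dioxin-4-one would give the aryl acetoacetate 3-bromo-4-methoxy-2-(2-methoxy-2-oxoacetyl)phenyl 3-oxobutanoate F1. Piperidinium acetate would then close it by Knoevenagel condensation to the coumarin methyl 3-acetyl-5-bromo-6-methoxy-2-oxo-2H-chromene-4-carboxylate F2. A Mukaiyama–Michael addition of 2-(trimethylsilyloxy)propene at C-4, catalysed by Cu(OTf)2 with a chiral bisoxazoline ligand, would set the aryl-bearing quaternary centre and give methyl 3-acetyl-5-bromo-6-methoxy-2-oxo-4-(2-oxopropyl)chromane-4-carboxylate F3. C-Prenylation of its β-keto lactone carbon with 7 and K2CO3 would give 13; only the epimer with acetyl cis to the 2-oxopropyl chain can be carried on with p-TsOH, and the route is rejoined at 14.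

2. Step 9. Oxidative addition at the doubly ortho-substituted aryl bromide may be slow, so that protodebromination or reduction of the ketone wins over ring closure. Fallback, setting out from 18: halogen–lithium exchange with t-BuLi at −100 °C in THF, transmetalation with CeCl3 and Parham-type intramolecular 1,2-addition of the aryl–cerium species to the ketone would give 19 directly, where the route is rejoined.

3. Step 8. The dienolate may form at the methyl group instead of the ring CH2, or the β,γ-enone may slip back into conjugation during the quench. Fallback, setting out from 16: soft enolisation with TBSOTf and Et3N would trap the thermodynamic dienolate as the silyl dienol ether dimethyl 2-(2-bromo-3,6-dimethoxyphenyl)-6-(tert-butyldimethylsilyloxy)-4-methyl-1-(3-methylbut-2-enyl)cyclohexa-3,5-diene-1,2-dicarboxylate F4, which can be purified; buffered protodesilylation (Bu4NF, AcOH, −78 °C) with α-protonation would then give 18, where the route is rejoined.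

**Further compounds**

F1 | step 6 | 3-bromo-4-methoxy-2-(2-methoxy-2-oxoacetyl)phenyl 3-oxobutanoate | CC(=O)CC(=O)Oc1ccc(OC)c(Br)c1C(=O)C(=O)OC
F2 | step 6 | methyl 3-acetyl-5-bromo-6-methoxy-2-oxo-2H-chromene-4-carboxylate | COC(=O)C1=C(C(C)=O)C(=O)Oc2ccc(OC)c(Br)c12
F3 | step 6 | methyl 3-acetyl-5-bromo-6-methoxy-2-oxo-4-(2-oxopropyl)chromane-4-carboxylate | CC(=O)C1C(=O)Oc2ccc(OC)c(Br)c2[C@]1(C(=O)OC)CC(C)=O
F4 | step 8 | dimethyl 2-(2-bromo-3,6-dimethoxyphenyl)-6-(tert-butyldimethylsilyloxy)-4-methyl-1-(3-methylbut-2-enyl)cyclohexa-3,5-diene-1,2-dicarboxylate | CC(C)=CC[C@]1(C(=O)OC)C(O[Si](C)(C)C(C)(C)C)=CC(C)=C[C@@]1(C(=O)OC)c1c(OC)ccc(OC)c1Br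
F0 | step 9 | none | none
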